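**Plan**
1. The retrosynthesis first opens the 1,4-dioxane at C3–O–C4′ and C2–O–C3′. This gives o-quinone 38 (from 6-oxotingenol 36) and tingenone 37, and both halves go back to one pentacycle, 33.
2. In 33, ring B is cut at C5–C6 and C9–C10. The enabling feature is that the neighbouring ring A atoms C5 (beside C4–CH3) and C10 (beside C1–H) carry the only two carbon links to the terpenoid part, C6 and quaternary C9. These four atoms plus C7 and C8 make up ring B, so ring A can arrive as a C5≡C10 aryne on a C6=C7–C8=C9 diene.
3. Forward order: ring C is 2-methylcyclohexane-1,3-dione. Ring D closes by an asymmetric aldol condensation, ring E by a second aldol condensation, ring B (bringing ring A) by the aryne [4+2], and the dioxane last.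
4. Stereochemistry: C14 comes from (S)-phenylalanine and C13 from a hydroxyl-directed cyclopropanation with reductive opening. C17 comes from a cuprate addition on the face away from the axial C13 methyl, and C18 and C20 from equilibration. C9 is set by α-face aryne approach, C8 by Li/NH3, and C3′/C4′ by suprafacial β-face cycloaddition.

Key step: step 22

Remark: atoms carry the friedelane numbers of the target from the first intermediate on (ring C = C8, C9, C11–C14; ring D = C13–C18; ring E = C17–C22; primes = tingenone-derived half; α below, β above the usual drawing). The epimerisable centres C9 (until step 20) and C20 are drawn in their equatorial, thermodynamically preferred form. MOM = methoxymethyl.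

**Aryne precursor**

Step 1
Reactants: 1 3-methylcatechol
Product: 2 1,2-bis(methoxymethoxy)-3-methylbenzene
Conditions: MOMCl, i-Pr2NEt, CH2Cl2, 0 °C to rt
Reagents that add atoms: chloromethyl methyl ether, COCCl
Why: O-alkylation to the bis-acetal; MOM ethers should withstand organolithiums, fluoride, DDQ and Li/NH3, and they leave in the same acid treatment as the ketal and the C6 ether.

Step 2
Reactants: 2 1,2-bis(methoxymethoxy)-3-methylbenzene
Product: 3 1-bromo-3,4-bis(methoxymethoxy)-2-methylbenzene
Conditions: NBS, MeCN, 0 °C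
Reagents that add atoms: N-bromosuccinimide, O=C1CCC(=O)N1Br
Why: Electrophilic aromatic bromination; the C2 oxygen can lie in the ring plane and directs para to C5, whereas the C3 oxygen is twisted between two ortho groups.

Step 3
Reactants: 3 1-bromo-3,4-bis(methoxymethoxy)-2-methylbenzene
Product: 5 3,4-bis(methoxymethoxy)-2-methylphenol, via dimethyl arylboronate 4 (not isolated)
Conditions: n-BuLi, THF, −78 °C; B(OMe)3; then H2O2, NaOH, 0 °C
Reagents that add atoms: hydrogen peroxide, OO; trimethyl borate, COB(OC)OC (held only in 4)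
Why: Bromine–lithium exchange, borylation and boronate oxidation (1,2-aryl shift to oxygen) replace Br by OH at the same carbon.

Step 4
Reactants: 5 3,4-bis(methoxymethoxy)-2-methylphenol
Product: 6 6-bromo-3,4-bis(methoxymethoxy)-2-methylphenol
Conditions: NBS, i-Pr2NH (cat.), CH2Cl2, −78 to 0 °C
Reagents that add atoms: N-bromosuccinimide, O=C1CCC(=O)N1Br
Why: Phenol-directed ortho bromination; C10 is the only free ortho position and is also para to the C3 oxygen.

Step 5
Reactants: 6 6-bromo-3,4-bis(methoxymethoxy)-2-methylphenol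
Product: 9 3,4-bis(methoxymethoxy)-2-methyl-6-(trimethylsilyl)phenyl triflate, via aryl trimethylsilyl ether 7 (not isolated), via lithium 2-silylphenolate 8 (not isolated)
Conditions: (Me3Si)2NH, THF, reflux, evaporation; n-BuLi, THF, −78 °C; Tf2O, −78 °C to rt
Reagents that add atoms: hexamethyldisilazane, C[Si](C)(C)N[Si](C)(C)C; triflic anhydride, O=S(=O)(OS(=O)(=O)C(F)(F)F)C(F)(F)F; n-butyllithium, [Li]CCCC (lithium held only in 8)
Why: O-silylation, bromine–lithium exchange with O-to-C silyl shift (retro-Brook rearrangement) and O-triflation form the standard one-pot route to 2-silylaryl triflates.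

**C/D/E tricycle**

Step 6
Reactants: 10 5-bromopent-1-ene; 11 acrolein
Product: 13 octa-1,7-dien-3-ol (racemic), via pent-4-enylmagnesium bromide 12 (not isolated)
Conditions: Mg, THF; 11, −78 to 0 °C; aq. NH4Cl
Reagents that add atoms: magnesium, [Mg] (held only in 12)
Why: Grignard formation and 1,2-addition to the enal.

Step 7
Reactants: 13 octa-1,7-dien-3-ol
Product: 14 octa-1,7-dien-3-one
Conditions: Dess–Martin periodinane, CH2Cl2, 0 °C
Reagents that add atoms: none
Why: Dess–Martin oxidation of the allylic alcohol under neutral, water-free conditions spares the polymerisable vinyl ketone.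

Step 8
Reactants: 14 octa-1,7-dien-3-one; 15 2-methylcyclohexane-1,3-dione
Product: 16 2-methyl-2-(3-oxooct-7-enyl)cyclohexane-1,3-dione
Conditions: Et3N (cat.), MeCN, rt
Reagents that add atoms: none
Why: Amine-catalysed Michael addition of the cyclic 1,3-dione forms C14–C15 and the prochiral quaternary C14.

Step 9
Reactants: 16 2-methyl-2-(3-oxooct-7-enyl)cyclohexane-1,3-dione
Product: 17 (S)-5-(but-3-enyl)-8a-methyl-3,4,8,8a-tetrahydronaphthalene-1,6(2H,7H)-dione (rings C and D; 14β-CH3; C8 and C17 ketones; C13=C18)
Conditions: (S)-phenylalanine, (+)-camphorsulfonic acid, DMF, 30 to 70 °C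
Reagents that add atoms: none
Why: Hajos–Parrish–Eder–Sauer–Wiechert-type aldol condensation in its primary-amino-acid form for chain-substituted triketones; the (S)-phenylalanine enamine attacks one of the two enantiotopic ring carbonyls, which closes ring D (C18–C13) and fixes C14 as S.

Step 10
Reactants: 17 butenyl enedione
Product: 18 (S)-8a-methyl-5-(3-oxobutyl)-3,4,8,8a-tetrahydronaphthalene-1,6(2H,7H)-dione
Conditions: PdCl2 (cat.), CuCl, O2, DMF/H2O, rt
Reagents that add atoms: water, O (source of the C21 oxygen; O2, O=O, is the terminal oxidant)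
Why: Wacker oxidation; Markovnikov hydroxypalladation of the monosubstituted alkene gives the C21 methyl ketone and leaves the tetrasubstituted enone untouched.

Step 11
Reactants: 18 trione
Product: 19 8,21-bis(ethylene ketal) of 18 (C17 enone free)
Conditions: TMSOCH2CH2OTMS, TMSOTf (cat.), CH2Cl2, −78 to −20 °C
Reagents that add atoms: 1,2-bis(trimethylsilyloxy)ethane, C[Si](C)(C)OCCO[Si](C)(C)C
Why: Silyl-triflate-catalysed dioxolane formation is fast for saturated ketones and slow for conjugated ones at low temperature, so C8 and C21 are masked selectively.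

Step 12
Reactants: 19 bis-ketal enone
Product: 20 17α-allylic alcohol (17R)
Conditions: KBH(s-Bu)3, THF, −78 °C; H2O
Reagents that add atoms: none
Why: 1,2-Reduction by a bulky trialkylborohydride, which reaches cyclohexenone carbonyls along the equatorial path (here from the β face) and so gives the pseudoaxial 17α-alcohol, as known for 4-en-3-one steroids.

Step 13
Reactants: 20 17α-allylic alcohol
Product: 21 13α,18α-methano (cyclopropane) 17α-alcohol
Conditions: Et2Zn, CH2I2, CH2Cl2, −10 °C to rt
Reagents that add atoms: diiodomethane, ICI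
Why: Simmons–Smith cyclopropanation (Furukawa reagent) directed by the zinc alkoxide; methylene is delivered syn to the 17α-oxygen, which is also the face away from the 14β-methyl, so the future C13 methyl carbon is bound α.

Step 14
Reactants: 21 cyclopropyl carbinol
Product: 22 13α,18α-methano 17-ketone
Conditions: Dess–Martin periodinane, NaHCO3, CH2Cl2, rt
Reagents that add atoms: none
Why: Buffered Dess–Martin oxidation leaves both dioxolanes and the cyclopropane intact.

Step 15
Reactants: 22 cyclopropyl ketone
Product: 23 trans-fused 13α,14β-dimethyl C/D decalone (C17 ketone; 18β-H; equatorial side chain)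
Conditions: Li, NH3(l)/THF, −78 to −33 °C; NH4Cl
Reagents that add atoms: none
Why: In this dissolving-metal cleavage of a conjugated cyclopropyl ketone the outer C18–CH2 bond breaks, since it overlaps best with the ketyl and releases a primary carbanion; this leaves the 13α-methyl trans to the 14β-methyl, and protonation of the enolate puts the C18 chain equatorial (18β-H) because the axial site faces the 14β-methyl.

Step 16
Reactants: 23 decalone bis-ketal
Product: 25 tricyclic C/D/E 17(22)-ene-8,21-dione (13α,14β-dimethyl; 18β-H), via triketone 24 (not isolated)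
Conditions: 3 M aq. HCl, MeOH, reflux
Reagents that add atoms: water, O
Why: Hydrolysis of both dioxolanes and intramolecular aldol condensation of the 1,5-diketone (second half of a Robinson annulation) close ring E between C22 and C17, while 18β-H, now γ to the enone, keeps the equatorial arrangement.

Step 17
Reactants: 25 tricyclic enedione
Product: 26 9α,20β-dimethyl derivative of 25
Conditions: LiN(i-Pr)2 (2.3 equiv), THF, −78 °C; MeI, −78 to −30 °C
Reagents that add atoms: iodomethane, CI
Why: Kinetic double enolate alkylation; C9 is the only enolisable position of the C8 ketone and the enone is deprotonated at α′ C20, and both new centres stay epimerisable (C9 is erased in step 20, C20 is settled by equilibration in steps 19, 25 and 26).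

Step 18
Reactants: 26 dimethyl enedione
Product: 27 9α,13α,14β,17β,20β-pentamethyl C/D/E 8,21-dione (trans C/D; cis D/E)
Conditions: MeLi, CuI, Et2O, 0 °C; BF3·OEt2, 26, −78 to −30 °C; aq. NH4Cl
Reagents that add atoms: lithium dimethylcuprate, [Li+].C[Cu-]C
Why: BF3-assisted Gilman cuprate 1,4-addition; attack axial to ring E and equatorial to ring D (β face) is the known course for 1(9)-octal-2-ones (cis-fused product) and is reinforced because the α face of C17 lies under the axial 13α-methyl, which sets the 17β-methyl cis to 18β-H.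

Step 19
Reactants: 27 dione
Product: 28 21-ethylene ketal of 27
Conditions: ethylene glycol, p-TsOH (cat.), toluene, reflux (Dean–Stark)
Reagents that add atoms: ethylene glycol, OCCO
Why: Acid-catalysed ketalisation selects C21, because the C8 carbonyl between quaternary C14 and C9(H)CH3 is as inert as that of 2,2,6-trimethylcyclohexanone, and enolisation under these conditions brings the C20 methyl into the equatorial β position.

Step 20
Reactants: 28 ketal ketone
Product: 29 C8 enol triflate (C8=C9)
Conditions: KN(SiMe3)2, THF, −78 to 0 °C; PhNTf2, −78 °C to rt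
Reagents that add atoms: N-phenylbis(trifluoromethanesulfonimide), O=S(=O)(N(c1ccccc1)S(=O)(=O)C(F)(F)F)C(F)(F)F
Why: Enolate O-triflation; C9–H is the only acidic position, so the tetrasubstituted enol triflate forms regiospecifically, as with 2,2,6-trimethylcyclohexanone.

Step 21
Reactants: 29 enol triflate; 30 (E)-2-(2-ethoxyvinyl)-4,4,5,5-tetramethyl-1,3,2-dioxaborolane
Product: 31 (E)-dienol ethyl ether EtO–C6H=C7H–C8=C9(CH3) on the C/D/E tricycle (21-ketal)
Conditions: Pd(OAc)2, SPhos, K3PO4, THF/H2O, 50 °C
Reagents that add atoms: none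
Why: Suzuki–Miyaura coupling with retention of the E geometry; hindered 2,6,6-trisubstituted cyclohexenyl triflates are known partners when an electron-rich biarylphosphine is used.

**Fragment union and endgame**

Step 22
Reactants: 31 dienol ethyl ether; 9 silylaryl triflate
Product: 33 6α-ethoxy-2,3-bis(methoxymethoxy)-24,29-dinorfriedela-1,3,5(10),7-tetraen-21-one ethylene ketal (9β-CH3), via aryne 32 (not isolated)
Conditions: CsF, MeCN/toluene, rt to 40 °C, 9 (excess) added slowly
Reagents that add atoms: none
Why: Fluoride attacks the silicon of 9 and triflate leaves, so aryne 32 is released slowly and is taken up by the electron-rich diene in a concerted, asynchronous [4+2] cycloaddition in which the C9–C10 bond runs ahead of C5–C6. The closest known reactions are Diels–Alder captures of arynes from 2-silylaryl triflates by 1-oxygenated dienes and the cycloadditions of 1-vinyl-2,6,6-trimethylcyclohexene with acetylenic dienophiles, which build the same kind of angular-methyl quaternary carbon. Ring B (C5–C6–C7–C8–C9–C10) closes as the six-membered ring of the cycloadduct by suprafacial bonding at both diene termini, and since C9 becomes quaternary the 1,4-dihydronaphthalene cannot aromatise. Only C8=C9 lies in ring C and the C7–C8 bond is free to rotate, but the skewed s-cis form is populated because the s-trans form would press C6 against quaternary C14. At C9 the aryne comes from the α face, opposite the pseudoaxial 14β-methyl next to C8, which turns the inside C9 methyl to β; at C6 the E enol ether holds OEt outside, hence cis to C11 and trans to the C9 methyl (6α), a centre erased in steps 23 and 26. The step needs regioselectivity and [4+2] in preference to ene and [2+2] paths: the bulky nucleophilic terminus C9 goes to C10, which has only C1–H beside it, the slim C6 goes to C5 beside the C4 methyl, and the ethoxy donor together with slow aryne release favours the cycloaddition.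

Step 23
Reactants: 33 6α-ethoxy pentacycle (one portion)
Product: 34 2,3-bis(methoxymethoxy) 7-en-6-one (21-ketal)
Conditions: DDQ, CH2Cl2/pH 7 buffer, 0 °C
Reagents that add atoms: water, O
Why: DDQ oxidation of a p-alkoxybenzylic and allylic ether; hydride abstraction from C6–H gives an oxocarbenium ion that water converts through the hemiketal into the enone, which is the chemistry of oxidative p-methoxybenzyl ether cleavage.

Step 24
Reactants: 34 enone
Product: 35 2,3-bis(methoxymethoxy) 6-ketone with 8α-H (21-ketal)
Conditions: Li, NH3(l)/THF, t-BuOH (1 equiv), −78 °C; NH4Cl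
Reagents that add atoms: none
Why: Dissolving-metal conjugate reduction; the C8 carbanion is protonated axially from the α face, away from the 9β- and 14β-methyls, which gives the trans B/C fusion, and the resulting enolate shields C6 from further reduction.

Step 25
Reactants: 35 protected 6-ketone
Product: 36 6-oxotingenol (2,3-dihydroxy-24,29-dinorfriedela-1,3,5(10)-triene-6,21-dione)
Conditions: 3 M aq. HCl, THF, 45 °C
Reagents that add atoms: water, O
Why: Acid hydrolysis of the two MOM acetals and the dioxolane, with C20 held in the equatorial β form by enolisation.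

Step 26
Reactants: 33 6α-ethoxy pentacycle (other portion)
Product: 37 tingenone (3-hydroxy-24,29-dinorfriedela-1(10),3,5,7-tetraene-2,21-dione)
Conditions: 1 M aq. HCl, THF, rt, argon, dark
Reagents that add atoms: water, O
Why: The same acetal hydrolysis, but here the p-oxygenated benzylic C6 ether ionises and, once O2 is free, ethanol is lost in a 1,6-elimination to the extended p-quinone methide, the usual path from p-hydroxybenzyl ethers to quinone methides.

Step 27
Reactants: 36 6-oxotingenol; 37 tingenone
Product: 39 target dimer CNP0106202.2 (3′β,4′β-dioxy bridge; 3′α-OH; 4′α-CH3), via o-quinone 38 (not isolated)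
Conditions: 36, Ag2O, Na2SO4, CH2Cl2, 0 °C, filtration through Celite into 37; rt, dark, argon
Reagents that add atoms: none
Why: Proposed new method: Ag2O dehydrogenates the catechol to the acyl-o-quinone 38, whose O=C3–C2=O unit serves as an electron-poor heterodiene towards the enolic C3′=C4′ bond of 37 in an inverse-electron-demand hetero-Diels–Alder reaction. The closest known type is the addition of o-quinones to enol ethers, enamines and styrenes to give 1,4-benzodioxanes, but a free enol of a hydroxy quinone methide has not been used as the 2π partner. The nucleophilic C4′ should bond to O3 because negative charge then builds on O2, para to the C6 ketone, and O2 closes onto C3′ as the hemiketal. Suprafacial addition makes the two C–O bonds cis. Ring A′ is flat and its nearest stereocentre C9′ is remote, so little facial bias is expected and the β-face adduct 39 has to be separated from its α-face isomer by chromatography.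

**Compound list**
1 | 3-methylcatechol | Cc1cccc(O)c1O | starting material
2 | 1,2-bis(methoxymethoxy)-3-methylbenzene | Cc1cccc(OCOC)c1OCOC | intermediate
3 | 1-bromo-3,4-bis(methoxymethoxy)-2-methylbenzene | Cc1c(Br)ccc(OCOC)c1OCOC | intermediate
4 | dimethyl [3,4-bis(methoxymethoxy)-2-methylphenyl]boronate | Cc1c(B(OC)OC)ccc(OCOC)c1OCOC | intermediate
5 | 3,4-bis(methoxymethoxy)-2-methylphenol | Cc1c(O)ccc(OCOC)c1OCOC | intermediate
6 | 6-bromo-3,4-bis(methoxymethoxy)-2-methylphenol | Cc1c(O)c(Br)cc(OCOC)c1OCOC | intermediate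
7 | [6-bromo-3,4-bis(methoxymethoxy)-2-methylphenoxy]trimethylsilane | Cc1c(O[Si](C)(C)C)c(Br)cc(OCOC)c1OCOC | intermediate
8 | lithium 3,4-bis(methoxymethoxy)-2-methyl-6-(trimethylsilyl)phenolate | [Li+].[O-]c1c(C)c(OCOC)c(OCOC)cc1[Si](C)(C)C | intermediate
9 | 3,4-bis(methoxymethoxy)-2-methyl-6-(trimethylsilyl)phenyl triflate | Cc1c(OS(=O)(=O)C(F)(F)F)c([Si](C)(C)C)cc(OCOC)c1OCOC | intermediate
10 | 5-bromopent-1-ene | C=CCCCBr | starting material
11 | acrolein | C=CC=O | starting material
12 | pent-4-enylmagnesium bromide | C=CCCC[Mg]Br | intermediate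
13 | octa-1,7-dien-3-ol (racemic) | C=CCCCC(O)C=C | intermediate
14 | octa-1,7-dien-3-one | C=CCCCC(=O)C=C | intermediate
15 | 2-methylcyclohexane-1,3-dione | CC1C(=O)CCCC1=O | starting material
16 | 2-methyl-2-(3-oxooct-7-enyl)cyclohexane-1,3-dione | CC1(CCC(=O)CCCC=C)C(=O)CCCC1=O | intermediate
17 | (S)-5-(but-3-enyl)-8a-methyl-3,4,8,8a-tetrahydronaphthalene-1,6(2H,7H)-dione | C[C@]12CCC(=O)C(CCC=C)=C1CCCC2=O | intermediate
18 | (S)-8a-methyl-5-(3-oxobutyl)-3,4,8,8a-tetrahydronaphthalene-1,6(2H,7H)-dione | C[C@]12CCC(=O)C(CCC(C)=O)=C1CCCC2=O | intermediate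
19 | 8,21-bis(ethylene ketal) of 18 | C[C@]12CCC(=O)C(CCC3(C)OCCO3)=C1CCCC24OCCO4 | intermediate
20 | 17α-allylic alcohol (17R) | C[C@]12CC[C@@H](O)C(CCC3(C)OCCO3)=C1CCCC24OCCO4 | intermediate
21 | 13α,18α-methano 17α-alcohol | C[C@]12CC[C@@H](O)[C@@]3(CCC4(C)OCCO4)C[C@@]13CCCC25OCCO5 | intermediate
22 | 13α,18α-methano 17-ketone | C[C@]12CCC(=O)[C@@]3(CCC4(C)OCCO4)C[C@@]13CCCC25OCCO5 | intermediate
23 | 13α,14β-dimethyl trans-decalone, 18β-H, bis-ketal | C[C@]12CCC(=O)[C@@H](CCC3(C)OCCO3)[C@]1(C)CCCC24OCCO4 | intermediate
24 | 8,17,21-triketone | C[C@]12CCC(=O)[C@@H](CCC(C)=O)[C@]1(C)CCCC2=O | intermediate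
25 | tricyclic C/D/E 17(22)-ene-8,21-dione | O=C1CCC[C@@]2(C)[C@@H]3CCC(=O)C=C3CC[C@]12C | intermediate
26 | 9α,20β-dimethyl enedione | C[C@@H]1CC[C@@]2(C)[C@@H]3C[C@@H](C)C(=O)C=C3CC[C@]2(C)C1=O | intermediate
27 | pentamethyl C/D/E 8,21-dione (17β-CH3, cis D/E) | C[C@@H]1CC[C@@]2(C)[C@@H]3C[C@@H](C)C(=O)C[C@]3(C)CC[C@]2(C)C1=O | intermediate
28 | 21-ethylene ketal 8-ketone | C[C@@H]1CC[C@@]2(C)[C@@H]3C[C@@H](C)C4(OCCO4)C[C@]3(C)CC[C@]2(C)C1=O | intermediate
29 | C8 enol triflate | O=S(=O)(OC1=C(C)CC[C@@]2(C)[C@@H]3C[C@@H](C)C4(OCCO4)C[C@]3(C)CC[C@]12C)C(F)(F)F | intermediate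
30 | (E)-2-(2-ethoxyvinyl)-4,4,5,5-tetramethyl-1,3,2-dioxaborolane | CCO/C=C/B1OC(C)(C)C(C)(C)O1 | starting material
31 | tricyclic (E)-dienol ethyl ether | CCO/C=C/C1=C(C)CC[C@@]2(C)[C@@H]3C[C@@H](C)C4(OCCO4)C[C@]3(C)CC[C@]12C | intermediate
32 | 4,5-bis(methoxymethoxy)-3-methylbenzyne (C5≡C10) | CC1=C(OCOC)C(OCOC)=CC#C1 | intermediate
33 | 6α-ethoxy 7-ene pentacycle, bis-MOM ether, 21-ketal | Cc1c(OCOC)c(OCOC)cc2c1[C@@H](OCC)C=C1[C@@]2(C)CC[C@@]2(C)[C@@H]3C[C@@H](C)C4(OCCO4)C[C@]3(C)CC[C@]12C | intermediate
34 | 7-en-6-one, bis-MOM ether, 21-ketal | Cc1c(OCOC)c(OCOC)cc2c1C(=O)C=C1[C@@]2(C)CC[C@@]2(C)[C@@H]3C[C@@H](C)C4(OCCO4)C[C@]3(C)CC[C@]12C | intermediate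
35 | 6-ketone, 8α-H, bis-MOM ether, 21-ketal | Cc1c(OCOC)c(OCOC)cc2c1C(=O)C[C@H]1[C@@]2(C)CC[C@@]2(C)[C@@H]3C[C@@H](C)C4(OCCO4)C[C@]3(C)CC[C@]12C | intermediate
36 | 6-oxotingenol | Cc1c(O)c(O)cc2c1C(=O)C[C@H]1[C@@]2(C)CC[C@@]2(C)[C@@H]3C[C@@H](C)C(=O)C[C@]3(C)CC[C@]12C | intermediate
37 | tingenone | CC1=C(O)C(=O)C=C2C1=CC=C1[C@@]2(C)CC[C@@]2(C)[C@@H]3C[C@@H](C)C(=O)C[C@]3(C)CC[C@]12C | intermediate
38 | o-quinone of 36 (24,29-dinorfriedela-1(10),4-diene-2,3,6,21-tetraone) | O=C1C=C2C(=C(C)C1=O)C(=O)C[C@H]1[C@@]2(C)CC[C@@]2(C)[C@@H]3C[C@@H](C)C(=O)C[C@]3(C)CC[C@]12C | intermediate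
39 | CNP0106202.2 | Cc1c2c(cc3c1C(=O)C[C@H]1[C@@]3(C)CC[C@@]3(C)[C@@H]4C[C@@H](C)C(=O)C[C@]4(C)CC[C@]13C)O[C@@]1(O)C(=O)C=C3C(=CC=C4[C@@]3(C)CC[C@@]3(C)[C@@H]5C[C@@H](C)C(=O)C[C@]5(C)CC[C@]43C)[C@@]1(C)O2 | target

**Totals:** 27 steps; longest linear sequence 21 steps (steps 6–25 and 27).

**Steps most likely to fail**

1. Step 27. The likely failures are little facial discrimination at the flat ring A′, hydrogen transfer between the enol or catechol and the quinone, and decay of the acyl-o-quinone before capture.
The fallback sets out from 37 and comes back at 39. Compound 37 is O-silylated (TBSCl, imidazole, DMF) to tingenone tert-butyldimethylsilyl enol ether F1. This places it in the enol ether class, whose hetero-Diels–Alder reactions with o-quinones are established. Cycloaddition with 38 (made from 36 with Ag2O and filtered) gives the silyl ketal F2. F2 cannot ring-open, so the facial isomers are separated at this stage as stable compounds. HF·pyridine in THF then frees the hemiketal 39.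

2. Step 22. The likely failures are an ene reaction of the aryne with the allylic C–H bonds of the C9 methyl or C11, [2+2] addition to the enol ether bond, and approach from the β face or with reversed orientation.
The fallback sets out from 3 and 31 and comes back at 34.
   - Bromine–lithium exchange on 3 and quenching with iodine give 1-iodo-3,4-bis(methoxymethoxy)-2-methylbenzene F3.
   - NBS brominates C10 (para to the C3 oxygen) to give the bromo iodide F4.
   - Selective iodine–magnesium exchange (i-PrMgCl·LiCl, −40 °C) gives the 2-bromoarylmagnesium chloride F5.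
   - Mild hydrolysis of 31 (oxalic acid on wet silica, CH2Cl2) gives the β,γ-unsaturated aldehyde F6.
   - Addition of F5 to F6 forms C5–C6 in the benzylic alcohol F7, and Dess–Martin oxidation gives the aryl ketone F8.
   - A palladium-catalysed intramolecular γ-arylation of the dienolate of F8 (Pd2(dba)3, P(t-Bu)3, Cs2CO3, toluene, 90 °C) forms C9–C10. α-Arylation is excluded because it would close a four-membered ring. The product is enone 34.
   - Since 33 is bypassed, 37 is then reached from 34 by Luche reduction (NaBH4, CeCl3·7H2O, MeOH) to the C6 allylic alcohol F9, followed by the acid treatment of step 26.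

3. Step 12. The likely failures are hydride delivery to the α face, which would steer the methylene of step 13 and hence the C13 methyl to the wrong side, or sluggish reduction of the tetrasubstituted enone.
The fallback sets out from 19 and comes back at 20. Luche reduction gives the equatorial 17β-alcohol F10. Mitsunobu inversion (4-nitrobenzoic acid, PPh3, DIAD, THF) gives the 17α 4-nitrobenzoate F11. Methanolysis (K2CO3, MeOH) then gives 20.

**Further compounds**
F1 | step 27 | tingenone 3-O-tert-butyldimethylsilyl enol ether | CC1=C(O[Si](C)(C)C(C)(C)C)C(=O)C=C2C1=CC=C1[C@@]2(C)CC[C@@]2(C)[C@@H]3C[C@@H](C)C(=O)C[C@]3(C)CC[C@]12C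
F2 | step 27 | 3′-O-tert-butyldimethylsilyl ketal of 39 | Cc1c2c(cc3c1C(=O)C[C@H]1[C@@]3(C)CC[C@@]3(C)[C@@H]4C[C@@H](C)C(=O)C[C@]4(C)CC[C@]13C)O[C@@]1(O[Si](C)(C)C(C)(C)C)C(=O)C=C3C(=CC=C4[C@@]3(C)CC[C@@]3(C)[C@@H]5C[C@@H](C)C(=O)C[C@]5(C)CC[C@]43C)[C@@]1(C)O2
F3 | step 22 | 1-iodo-3,4-bis(methoxymethoxy)-2-methylbenzene | Cc1c(I)ccc(OCOC)c1OCOC
F4 | step 22 | 1-bromo-2-iodo-4,5-bis(methoxymethoxy)-3-methylbenzene | Cc1c(I)c(Br)cc(OCOC)c1OCOC
F5 | step 22 | [6-bromo-3,4-bis(methoxymethoxy)-2-methylphenyl]magnesium chloride | Cc1c([Mg]Cl)c(Br)cc(OCOC)c1OCOC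
F6 | step 22 | tricyclic β,γ-unsaturated aldehyde OHC–C7H2–C8=C9 | O=CCC1=C(C)CC[C@@]2(C)[C@@H]3C[C@@H](C)C4(OCCO4)C[C@]3(C)CC[C@]12C
F7 | step 22 | C6 benzylic alcohol (either C6 epimer) | Cc1c(C(O)CC2=C(C)CC[C@@]3(C)[C@@H]4C[C@@H](C)C5(OCCO5)C[C@]4(C)CC[C@]23C)c(Br)cc(OCOC)c1OCOC
F8 | step 22 | 2-bromoaryl β,γ-unsaturated ketone | Cc1c(C(=O)CC2=C(C)CC[C@@]3(C)[C@@H]4C[C@@H](C)C5(OCCO5)C[C@]4(C)CC[C@]23C)c(Br)cc(OCOC)c1OCOC
F9 | step 22 | 7-en-6-ol pentacycle (either C6 epimer) | Cc1c(OCOC)c(OCOC)cc2c1C(O)C=C1[C@@]2(C)CC[C@@]2(C)[C@@H]3C[C@@H](C)C4(OCCO4)C[C@]3(C)CC[C@]12C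
F10 | step 12 | 17β-allylic alcohol | C[C@]12CC[C@H](O)C(CCC3(C)OCCO3)=C1CCCC24OCCO4
F11 | step 12 | 17α 4-nitrobenzoate | C[C@]12CC[C@@H](OC(=O)c3ccc(cc3)[N+](=O)[O-])C(CCC4(C)OCCO4)=C1CCCC25OCCO5
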